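**Retrosynthetic overview**
- The target is (2S,4R)-5,7-dimethoxy-8-prenylflavan-4-ol (2,4-trans). Disconnect C3–C4 and O1–C2 together: salicylaldehyde 7 + styrene 8, joined by ketyl-radical addition to styrene followed by radical-polar crossover ring closure.
- Aldehyde 7 comes from ortho-formylation of prenylphenol 6, which comes from ortho-C-prenylation of 3,5-dimethoxyphenol 4.
- Phenol 4 comes from C–H borylation/oxidation of 1,3-dimethoxybenzene 2, made from resorcinol 1.
- Ring order: ring A (from resorcinol) and the phenyl ring (from styrene) are bought intact. Only the pyran ring is built, in the last step, where both stereocentres are set.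

Assumptions: the one-pot borylation/oxidation (step 2) is counted as one step. In step 5, which enantiomer of TRIP gives (4R) must be found experimentally.

**Step 1**
Reactants: 1, resorcinol (benzene-1,3-diol)
Product: 2, 1,3-dimethoxybenzene
Conditions: Me2SO4 (2.4 equiv), K2CO3 (3 equiv), acetone, reflux
Reagents that add atoms: dimethyl sulfate, COS(=O)(=O)OC
Why: Williamson O-methylation of both phenols; no stereocentre is involved.

**Step 2**
Reactants: 2, 1,3-dimethoxybenzene
Product: 4, 3,5-dimethoxyphenol (via aryl boronate 3, 2-(3,5-dimethoxyphenyl)-4,4,5,5-tetramethyl-1,3,2-dioxaborolane, not isolated)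
Conditions: [Ir(OMe)(cod)]2 (1 mol%), dtbpy (2 mol%), B2pin2 (0.7 equiv), THF, 80 °C; evaporate; then Oxone (1 equiv), acetone/H2O, rt
Reagents that add atoms: B2pin2, CC1(C)OB(OC1(C)C)B1OC(C)(C)C(C)(C)O1 (boron only in 3); Oxone, [K+].[O-]S(=O)(=O)OO (the phenol oxygen)
Why: sterically controlled Ir-catalysed aromatic C–H borylation takes the only C–H not ortho to a methoxy group (C5), and ipso-oxidation of the aryl boronate gives the phenol.

**Step 3**
Reactants: 4, 3,5-dimethoxyphenol (1.5 equiv); 5, prenyl bromide (1-bromo-3-methylbut-2-ene, 1.0 equiv)
Product: 6, 3,5-dimethoxy-2-(3-methylbut-2-en-1-yl)phenol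
Conditions: NaH (1.5 equiv), toluene, 0 °C to rt; chromatography, excess 4 recycled
Reagents that add atoms: none
Why: ortho-C-alkylation of a tight sodium phenoxide ion pair in a non-polar solvent (SN2 at the primary carbon gives the linear prenyl group); the two ortho positions are equivalent and the para position is flanked by two methoxy groups.

**Step 4**
Reactants: 6, 3,5-dimethoxy-2-(3-methylbut-2-en-1-yl)phenol
Product: 7, 2-hydroxy-4,6-dimethoxy-3-(3-methylbut-2-en-1-yl)benzaldehyde
Conditions: MgCl2 (2 equiv), Et3N (4 equiv), (CH2O)n (6 equiv), MeCN, reflux; cold aq. NH4Cl work-up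
Reagents that add atoms: paraformaldehyde (formaldehyde), C=O
Why: Casnati–Skattebøl magnesium-templated ortho-formylation (ortho-hydroxymethylation, then hydride transfer to excess formaldehyde) can only take the one free ortho position; the basic medium leaves the prenyl alkene untouched.

**Step 5 (key step)**
Reactants: 7, 2-hydroxy-4,6-dimethoxy-3-(3-methylbut-2-en-1-yl)benzaldehyde; 8, styrene (5 equiv)
Product: 9, (2S,4R)-5,7-dimethoxy-8-(3-methylbut-2-en-1-yl)-2-phenylchroman-4-ol (2,4-trans; target)
Conditions: fac-Ir(ppy)3 (2 mol%), TRIP (10 mol%, the enantiomer that gives the drawn 4R configuration), toluene/1,4-dioxane 4:1, 0.1 M, blue LEDs (450 nm), 0 °C, Ar; Et3N quench before concentration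
Reagents that add atoms: none
Why: Proposed new method: a redox-neutral asymmetric ketyl–olefin [4+2] annulation in which excited Ir(III) and the chiral phosphoric acid reduce the two-point H-bonded salicylaldehyde by proton-coupled electron transfer to a neutral ketyl held on the chiral phosphate; this radical adds to the CH2 terminus of styrene (C3–C4 bond, C4 set as R in the chiral H-bonded complex), the resulting secondary benzylic radical (about +0.4 V) is oxidised by Ir(IV) (+0.77 V) to the benzylic cation, and the ortho-phenol closes the ring through a chair-like transition state with phenyl equatorial and the C4–OH pseudo-axial (avoiding A(1,3) strain with the 5-OMe), giving the 2,4-trans (2S) ether; the closest known reaction types are chiral-phosphoric-acid-controlled PCET ketyl couplings (enantioselective aza-pinacol cyclisation) and photoredox radical-polar crossover oxy-functionalisation of styrenes, and the prenyl alkene is too poor a radical acceptor and too hard to oxidise to interfere.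

**Compound list**
1 | resorcinol | Oc1cccc(O)c1 | starting material
2 | 1,3-dimethoxybenzene | COc1cccc(OC)c1 | intermediate
3 | 2-(3,5-dimethoxyphenyl)-4,4,5,5-tetramethyl-1,3,2-dioxaborolane | COc1cc(OC)cc(c1)B1OC(C)(C)C(C)(C)O1 | intermediate (not isolated)
4 | 3,5-dimethoxyphenol | COc1cc(O)cc(OC)c1 | intermediate
5 | prenyl bromide (1-bromo-3-methylbut-2-ene) | CC(C)=CCBr | starting material
6 | 3,5-dimethoxy-2-(3-methylbut-2-en-1-yl)phenol | COc1cc(O)c(CC=C(C)C)c(OC)c1 | intermediate
7 | 2-hydroxy-4,6-dimethoxy-3-(3-methylbut-2-en-1-yl)benzaldehyde | COc1cc(OC)c(C=O)c(O)c1CC=C(C)C | intermediate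
8 | styrene | C=Cc1ccccc1 | starting material
9 | (2S,4R)-5,7-dimethoxy-8-(3-methylbut-2-en-1-yl)-2-phenylchroman-4-ol | COc1cc(OC)c2c(c1CC=C(C)C)O[C@H](c1ccccc1)C[C@H]2O | target

**Totals**
Total steps: 5 (step 2 is a one-pot borylation/oxidation). Longest linear sequence: 5 steps (1 → 2 → 4 → 6 → 7 → 9).

**Three steps most likely to fail**
1. Step 5. The hindered, electron-rich ketyl may dimerise (pinacol) instead of adding to styrene, ee or dr may be low, and the acid-labile 2,4,6-trioxygenated benzylic alcohol may ionise or eliminate. Fallback: run the same annulation racemically with diphenyl phosphate to (±)-trans-9, then obtain the (2S,4R) enantiomer by lipase-catalysed acylative kinetic resolution (vinyl acetate), so stereocontrol no longer depends on the radical step.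
2. Step 3. O-alkylation, para-alkylation and bis-prenylation compete with the ortho-C-prenylation. Fallback: O-alkylate 4 with 3-chloro-3-methylbut-1-yne (DBU, cat. CuCl2), semi-hydrogenate (Lindlar) to the 1,1-dimethylallyl ether, and run an aromatic Claisen rearrangement, which delivers the ortho-prenyl phenol 6 regiospecifically (two extra steps).
3. Step 4. The hindered, very electron-rich phenol may give diarylmethane by-products or low conversion. Fallback: reverse the order: formylate 4 first to 2-hydroxy-4,6-dimethoxybenzaldehyde, then install the prenyl group at C3 by the propargyl ether / Lindlar / Claisen sequence.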